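**Retrosynthetic overview**

1. Locants follow the target SMILES: C1 (CH–OAng), C2 (CH2), C3 (CHOH), C4 (C–CH3), C5, C6, C7 (cyclobutane CH), C8 (C=O), C9 (CH2), C10 (CH–CH3), C11 (C(CH3)CH2OAc); cyclobutane C4–C5–C6–C7.
2. Feature: C11 is quaternary (CH3, CH2O) and lies beside oxygenated C1, so it can be the end point of a 1,2-shift of C6 from C1; the seven-membered ring C1–C2–C3–C4–C5–C6–C11 is then the enlarged six-membered bridge C4–C3–C2–C1–C6 of a tricyclo[4.4.0.0(2,7)]decane.
3. Disconnections (retro): C1–H and the CH2O acetate by Evans–Tishchenko reduction; C6–C11 by semipinacol shift in a C1 (2-methyloxiranyl) carbinol; C1–C11 by isopropenyl addition to a C1 ketone; C6–C7 by C7 enolate alkylation of a C6 bromide in a cis-decalin; C4–C7 and C5–C10 by Diels–Alder reaction of 2-methoxy-5-methyl-1,4-benzoquinone with a 2-silyloxypenta-1,3-diene.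
4. Ring order (forward): ring A (C1–C6, the quinone), ring B (C4, C7, C8, C9, C10, C5; cycloaddition), cyclobutane (alkylation), seven-membered ring (ring expansion).

Key step: step 12

Assumption: for the BINOL/TiCl2(OiPr)2 catalyst in step 2, the ligand enantiomer that furnishes the adduct as drawn is the one used.

**Route**

Step 1
Reactants: 1 (E)-pent-3-en-2-one
Product: 2 (E)-2-(triisopropylsilyloxy)penta-1,3-diene
Conditions: iPr3SiOTf, Et3N, Et2O, 0 °C to rt
Reagents that add atoms: triisopropylsilyl trifluoromethanesulfonate, CC(C)[Si](OS(=O)(=O)C(F)(F)F)(C(C)C)C(C)C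
Why: Silyl dienol ether formation by soft enolisation at the methyl group (kinetic α′ position) and O-silylation should give the cross-conjugated 2-silyloxy diene with the (E) geometry of the C9=C10 bond retained.

Step 2
Reactants: 3 2-methoxy-5-methyl-1,4-benzoquinone; 2 (E)-2-(triisopropylsilyloxy)penta-1,3-diene
Product: 4 (4aS,8R,8aR)-2-methoxy-4a,8-dimethyl-6-(triisopropylsilyloxy)-4a,5,8,8a-tetrahydronaphthalene-1,4-dione (cis-fused; target locants: C3 and C6 carbonyls; C1 OMe; C8 silyl enol ether; C10 methyl cis to the C5–C6 bond)
Conditions: BINOL/TiCl2(OiPr)2 (10 mol %; the enantiomer of BINOL that gives the (4aS,8R,8aR) adduct), 4 Å MS, toluene/CH2Cl2, −30 to 0 °C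
Reagents that add atoms: none
Why: Catalytic enantioselective quinone Diels–Alder reaction under a chiral binaphthol Lewis acid of tetravalent titanium, which chelates the C6 carbonyl oxygen and the methoxy oxygen, so that the methyl-bearing C4=C5 bond is the dienophile (the methoxy-bearing bond is deactivated), the nucleophilic CH2 terminus of the diene (C7) bonds to C4 (β to the activated C6 carbonyl), endo addition gives the cis ring fusion with the C10 methyl cis to the C5–C6 bond, and the ligand sets the absolute configuration of C4, C5 and C10.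

Step 3
Reactants: 4 Diels–Alder adduct
Product: 5 C6 alcohol (OH trans to H-5, on the face of the C5–C10 bond; C3 vinylogous ester and C8 silyl enol ether kept)
Conditions: NaBH4, CeCl3·7H2O, MeOH/CH2Cl2, −78 °C
Reagents that add atoms: none
Why: Luche 1,2-reduction should take only the C6 carbonyl, because the C3 carbonyl is a vinylogous ester flanked by quaternary C4, and hydride should enter from the convex face (anti to the pseudoaxial C4–C7 bond that lies 1,3 to C6), which sets C6 with the hydroxyl trans to H-5.

Step 4
Reactants: 5 C6 alcohol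
Product: 6 C6 bromide (Br cis to H-5; inverted)
Conditions: CBr4, PPh3, CH2Cl2, 0 °C
Reagents that add atoms: carbon tetrabromide, BrC(Br)(Br)Br
Why: Appel bromination: bromide displaces the oxyphosphonium group by SN2 with inversion, which puts bromine equatorial and cis to H-5 as needed for later backside attack by C7, while SN2′ attack is disfavoured because C2 is the electron-rich α-carbon of the vinylogous ester.

Step 5
Reactants: 6 C6 bromide
Product: 7 C3 allylic alcohol (OH trans to the C4 methyl; C1(OMe)=C2 enol ether; C6 bromide; C8 silyl enol ether)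
Conditions: iBu2AlH, CH2Cl2, −78 °C; aq. potassium sodium tartrate
Reagents that add atoms: none
Why: 1,2-Reduction of the vinylogous ester carbonyl (the first stage of a Stork–Danheiser sequence, stopped at the allylic alcohol) tolerates the allylic bromide and the silyl enol ether at −78 °C, and hydride should attack from the convex face anti to the axial C4–C7 bond, which sets C3 with the hydroxyl trans to the C4 methyl.

Step 6
Reactants: 7 C3 allylic alcohol
Product: 8 C3 tert-butyldimethylsilyl ether
Conditions: TBSOTf, 2,6-lutidine, CH2Cl2, −78 °C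
Reagents that add atoms: tert-butyldimethylsilyl trifluoromethanesulfonate, CC(C)(C)[Si](C)(C)OS(=O)(=O)C(F)(F)F
Why: Silylation of the hindered secondary alcohol with the silyl triflate and a non-nucleophilic base, run cold and at once because the 3-methoxyallylic alcohol ionises with acid, affects no stereocentre.

Step 7
Reactants: 8 C3 silyl ether
Product: 10 tricyclic enol ether ketone (tricyclo[4.4.0.0(2,7)]decane core; cyclobutane C4–C5–C6–C7; C1(OMe)=C2; C3 OTBS on the C7 side; C8 ketone; C10 methyl on the C6 side), via bromo ketone 9 (not isolated)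
Conditions: Bu4NF, t-BuOH, THF, −20 °C to rt
Reagents that add atoms: none
Why: Fluoride cleaves the silyl enol ether to the C8 ketone/enolate, which equilibrates through t-BuOH to the C7 enolate and should close the cyclobutane by intramolecular SN2 alkylation (4-exo-tet) of the 2-alkoxyallylic bromide at C6 with inversion, the intramolecular counterpart of enolate alkylation with 2-methoxyallyl bromide and of the keto-halide closure known for bicyclo[3.1.1]heptanes from cis-decalins; the cis fusion holds C7 axial on ring A and the equatorial C6–Br bond anti to C5–C4, the C9 enolate cannot reach the backside of C6, and C6 and C7 are fixed by the ring constraint.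

Step 8
Reactants: 10 tricyclic enol ether ketone
Product: 12 C1 ketone with C8 alcohol and C3 OTBS, via C8 alcohol 11 (not isolated)
Conditions: NaBH4, MeOH, 0 °C; then aq. oxalic acid, THF, 0 °C to rt
Reagents that add atoms: water, O
Why: Chemoselective NaBH4 reduction parks the C8 carbonyl as an alcohol (hydride expected from the C6 side, away from the C4 methyl that overhangs the C8–C10 bridge; the C8 configuration is inconsequential because it is reoxidised in step 10), and mild aqueous acid then hydrolyses the methyl enol ether by C2 protonation to the C1 ketone without loss of the β-silyloxy group.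

Step 9
Reactants: 12 C1 ketone; 13 isopropenylmagnesium bromide
Product: 14 C1 tertiary allylic alcohol (isopropenyl on the C5 side; OH on the C7 side cis to OTBS; C8 alcohol)
Conditions: CH2=C(CH3)MgBr (3 equiv), CeCl3, THF, −78 °C
Reagents that add atoms: none
Why: 1,2-Addition of the organocerium reagent CH2=C(CH3)CeCl2 (which suppresses enolisation and β-elimination of the silyloxy group) to the C1 ketone should occur from the C5 side of the three-carbon bridge, anti to the C3 silyloxy group that blocks the C7 side, which sets C1.

Step 10
Reactants: 14 diol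
Product: 15 C8 ketone with C1 tertiary allylic alcohol
Conditions: Dess–Martin periodinane, NaHCO3, CH2Cl2, rt
Reagents that add atoms: none
Why: Dess–Martin oxidation converts the secondary C8 alcohol back into the ketone and removes the transient C8 stereocentre, while the tertiary allylic alcohol, the alkene and the silyl ether are inert.

Step 11
Reactants: 15 tertiary allylic alcohol
Product: 16 epoxy alcohol (C1 carbinol bearing a 2-methyloxiran-2-yl group; C3 OTBS; C8 ketone)
Conditions: VO(acac)2 (5 mol %), t-BuOOH, CH2Cl2, 0 °C to rt
Reagents that add atoms: tert-butyl hydroperoxide, CC(C)(C)OO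
Why: Hydroxyl-directed epoxidation, in which VO(acac)2 binds the C1 hydroxyl as its alkoxide and delivers the peroxide oxygen to the alkene face on the side of the C1–O bond; in the reactive rotamer the C2 methylene and not the C6 methine lies next to the C11 methyl (least allylic 1,2-strain), which sets C11 as drawn.

Step 12
Reactants: 16 epoxy alcohol
Product: 17 ring-expanded diketone (tricyclo[5.4.0.0(2,8)]undecane core; C1 and C8 ketones; C11 with CH3 on the C5 side and CH2OH on the C7 side; C3 OTBS)
Conditions: Et2AlCl, CH2Cl2, −78 to 0 °C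
Reagents that add atoms: none
Why: Et2AlCl deprotonates the tertiary alcohol (ethane is lost) to the C1–O–Al(Et)Cl alkoxide, the same aluminium centre binds the epoxide oxygen, the tertiary C11–O bond ionises, and the C1–C6 bond held anti to it shifts from C1 to C11 while the C1 alkoxide collapses to the ketone; this is the Lewis-acid-promoted semipinacol rearrangement of a tertiary 2,3-epoxy alcohol with ring expansion. The seven-membered ring C1–C2–C3–C4–C5–C6–C11 is closed by insertion of C11 into the C1–C6 bond of the six-membered bridge (one-carbon enlargement by 1,2-alkyl shift), not by an end-to-end cyclisation. The only new stereocentre, C11, arises by inversion at the epoxide carbon, so the configuration installed in step 11 is transmitted, and C6 migrates with retention. The step needs C6 and not C2 to migrate: C6 is the more substituted carbon, C2 is deactivated by the β-silyloxy group at C3, and the chelated rotamer with the C11 methyl anti to the bulky aluminium alkoxide is the one that places C1–C6 anti to the breaking C–O bond. The α-carbon of the new β-hydroxy ketone is quaternary, so neither dehydration nor epimerisation can follow.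

Step 13
Reactants: 17 ring-expanded hydroxy diketone
Product: 18 C1 alcohol (OH cis to the C11 methyl) with C11 CH2OAc
Conditions: SmI2 (20 mol %), CH3CHO, THF, −10 °C
Reagents that add atoms: acetaldehyde, CC=O
Why: Evans–Tishchenko reduction: the primary hydroxyl forms a samarium-bound hemiacetal with acetaldehyde that delivers hydride intramolecularly to the C1 carbonyl on the face of the CH2O arm and itself becomes the acetate, so C1–OH is set cis to the C11 methyl and the C8 ketone, which has no directing hydroxyl, should stay untouched.

Step 14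
Reactants: 18 hydroxy acetate
Product: 19 C1 angelate (C3 OTBS)
Conditions: angelic acid, 2,4,6-Cl3C6H2COCl, Et3N, toluene, rt; then 18, 80 °C
Reagents that add atoms: angelic acid ((Z)-2-methylbut-2-enoic acid), C/C=C(/C)C(=O)O
Why: Yamaguchi-type esterification of the hindered secondary alcohol with the preformed mixed anhydride, run without a nucleophilic amine catalyst so that the (Z)-enoate is not isomerised to the tiglate and under weakly basic conditions that disfavour acetyl migration from the CH2O arm.

Step 15
Reactants: 19 silyl ether
Product: 20 target compound CNP0212099.1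
Conditions: HF·pyridine, pyridine, THF, 0 °C to rt
Reagents that add atoms: none
Why: Fluoride cleavage of the silyl ether under buffered acidic conditions should leave both esters, the ketone and the (Z)-alkene intact and avoids base-induced acyl migration between O-1 and O-3.

**Compound list**

1 | (E)-pent-3-en-2-one | C/C=C/C(C)=O | starting material
2 | (E)-2-(triisopropylsilyloxy)penta-1,3-diene | C=C(O[Si](C(C)C)(C(C)C)C(C)C)/C=C/C | intermediate
3 | 2-methoxy-5-methyl-1,4-benzoquinone | COC1=CC(=O)C(C)=CC1=O | starting material
4 | (4aS,8R,8aR)-2-methoxy-4a,8-dimethyl-6-(triisopropylsilyloxy)-4a,5,8,8a-tetrahydronaphthalene-1,4-dione | COC1=CC(=O)[C@@]2(C)CC(O[Si](C(C)C)(C(C)C)C(C)C)=C[C@@H](C)[C@H]2C1=O | intermediate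
5 | C6 alcohol of 4 (OH trans to H-5) | COC1=CC(=O)[C@@]2(C)CC(O[Si](C(C)C)(C(C)C)C(C)C)=C[C@@H](C)[C@H]2[C@H]1O | intermediate
6 | C6 bromide (Br cis to H-5) | COC1=CC(=O)[C@@]2(C)CC(O[Si](C(C)C)(C(C)C)C(C)C)=C[C@@H](C)[C@H]2[C@@H]1Br | intermediate
7 | C3 allylic alcohol (OH trans to C4 methyl), C6 bromide | COC1=C[C@@H](O)[C@@]2(C)CC(O[Si](C(C)C)(C(C)C)C(C)C)=C[C@@H](C)[C@H]2[C@@H]1Br | intermediate
8 | C3 tert-butyldimethylsilyl ether of 7 | COC1=C[C@@H](O[Si](C)(C)C(C)(C)C)[C@@]2(C)CC(O[Si](C(C)C)(C(C)C)C(C)C)=C[C@@H](C)[C@H]2[C@@H]1Br | intermediate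
9 | bromo ketone (C8 ketone, C6 bromide, C3 OTBS) | COC1=C[C@@H](O[Si](C)(C)C(C)(C)C)[C@@]2(C)CC(=O)C[C@@H](C)[C@H]2[C@@H]1Br | intermediate (not isolated)
10 | tricyclic enol ether ketone (cyclobutane C4–C5–C6–C7) | COC1=C[C@@H](O[Si](C)(C)C(C)(C)C)[C@]2(C)[C@@H]3[C@H]1[C@H]2C(=O)C[C@H]3C | intermediate
11 | C8 alcohol of 10 (OH on the C4 side) | COC1=C[C@@H](O[Si](C)(C)C(C)(C)C)[C@]2(C)[C@@H]3[C@H]1[C@H]2[C@H](O)C[C@H]3C | intermediate (not isolated)
12 | tricyclic C1 ketone with C8 alcohol and C3 OTBS | O=C1C[C@@H](O[Si](C)(C)C(C)(C)C)[C@]2(C)[C@@H]3[C@H]1[C@H]2[C@H](O)C[C@H]3C | intermediate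
13 | isopropenylmagnesium bromide | C=C(C)[Mg]Br | starting material
14 | C1 isopropenyl carbinol with C8 alcohol | O[C@@]1(C(C)=C)C[C@@H](O[Si](C)(C)C(C)(C)C)[C@]2(C)[C@@H]3[C@H]1[C@H]2[C@H](O)C[C@H]3C | intermediate
15 | C1 isopropenyl carbinol with C8 ketone | O[C@@]1(C(C)=C)C[C@@H](O[Si](C)(C)C(C)(C)C)[C@]2(C)[C@@H]3[C@H]1[C@H]2C(=O)C[C@H]3C | intermediate
16 | epoxy alcohol (C1 carbinol with 2-methyloxiran-2-yl group) | O[C@@]1([C@@]4(C)CO4)C[C@@H](O[Si](C)(C)C(C)(C)C)[C@]2(C)[C@@H]3[C@H]1[C@H]2C(=O)C[C@H]3C | intermediate
17 | ring-expanded diketone with C11 CH2OH | O=C1C[C@@H](O[Si](C)(C)C(C)(C)C)[C@]2(C)[C@@H]3[C@@H]([C@H]2C(=O)C[C@H]3C)[C@@]1(C)CO | intermediate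
18 | C1 alcohol with C11 CH2OAc | O[C@@H]1C[C@@H](O[Si](C)(C)C(C)(C)C)[C@]2(C)[C@@H]3[C@@H]([C@H]2C(=O)C[C@H]3C)[C@@]1(C)COC(C)=O | intermediate
19 | C1 angelate, C3 OTBS | C/C=C(/C)C(=O)O[C@@H]1C[C@@H](O[Si](C)(C)C(C)(C)C)[C@]2(C)[C@@H]3[C@@H]([C@H]2C(=O)C[C@H]3C)[C@@]1(C)COC(C)=O | intermediate
20 | CNP0212099.1 | C/C=C(/C)C(=O)O[C@@H]1C[C@@H](O)[C@]2(C)[C@@H]3[C@@H]([C@H]2C(=O)C[C@H]3C)[C@@]1(C)COC(C)=O | target

**Totals**

Total step count: 15. Longest linear sequence: 15 steps (1 to 20; the quinone 3 enters at step 2 and the Grignard reagent 13 at step 9).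

**Steps most likely to fail**

1. Step 12 (key step). The activated epoxide may be opened by chloride or lose a proton from C11 before the shift, or the C1–C2 bond may migrate from the other chelated rotamer. The fallback sets out from 16 and replaces chelate control by a non-chelated, sterically fixed rotamer. The tertiary hydroxyl is silylated with N-trimethylsilylimidazole (CH2Cl2, rt) to the C1 trimethylsilyl ether F1. F1 is then rearranged with TiCl4 in CH2Cl2 at −78 °C (silyl-ether variant of the semipinacol shift). The siloxy group keeps the C11 methyl anti to itself and therefore C1–C6 anti to the epoxide C–O bond, and the silyl group is lost as the carbonyl forms. Aqueous work-up comes back to the route at 17.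

2. Step 7. Ionisation or elimination of the 2-alkoxyallylic bromide, fluoride attack on the C3 silyl ether followed by O-alkylation at C6, or intermolecular alkylation may outrun the strained four-membered ring closure. The fallback sets out from 6, where C3 is still the vinylogous ester carbonyl and the C6 bromide is a γ-bromo enone that does not ionise. Bu4NF/t-BuOH in THF should give, through the bromo diketone F2, the tricyclic methoxy enone F3. The C8 ketone is then masked in the flask as its lithium enolate (LiN(SiMe3)2, THF, −78 °C), and iBu2AlH reduces the C3 carbonyl to the allylic alcohol F4. The facial bias at C3 is small in the tricycle, so the unwanted C3 epimer would be separated and returned to F3 with MnO2. Silylation of F4 (TBSCl, imidazole, DMF) comes back to the route at 10.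

3. Step 2. The catalyst may give insufficient enantioselectivity, chelate control of the regiochemistry may be lost, or the Lewis acid may strip the silyl enol ether. The fallback sets out from 2 and 3 and trades asymmetric catalysis for a racemic cycloaddition and a resolution. Uncatalysed reaction in toluene (rt to 60 °C), whose regiochemistry follows the intrinsic polarisation of the quinone and whose endo course gives the same relative configuration, should give 4 together with its enantiomer F5. Luche reduction as in step 3 gives 5 together with its enantiomer F6. Esterification with (S)-O-acetylmandelic acid (DCC, DMAP, CH2Cl2) gives the diastereomeric esters F7 (from 5) and F8 (from F6), which are separated by chromatography or crystallisation. Methanolysis of F7 (K2CO3, MeOH, 0 °C) comes back to the route at 5.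

**Further compounds**

F1 | step 12 | C1 trimethylsilyl ether of epoxy alcohol 16 | C[Si](C)(C)O[C@@]1([C@@]4(C)CO4)C[C@@H](O[Si](C)(C)C(C)(C)C)[C@]2(C)[C@@H]3[C@H]1[C@H]2C(=O)C[C@H]3C
F2 | step 7 | bromo diketone (C3 vinylogous ester, C8 ketone, C6 bromide) | COC1=CC(=O)[C@@]2(C)CC(=O)C[C@@H](C)[C@H]2[C@@H]1Br
F3 | step 7 | tricyclic methoxy enone with C8 ketone | COC1=CC(=O)[C@]2(C)[C@@H]3[C@H]1[C@H]2C(=O)C[C@H]3C
F4 | step 7 | tricyclic C3 allylic alcohol with C8 ketone | COC1=C[C@@H](O)[C@]2(C)[C@@H]3[C@H]1[C@H]2C(=O)C[C@H]3C
F5 | step 2 | enantiomer of adduct 4 | COC1=CC(=O)[C@]2(C)CC(O[Si](C(C)C)(C(C)C)C(C)C)=C[C@H](C)[C@@H]2C1=O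
F6 | step 2 | enantiomer of alcohol 5 | COC1=CC(=O)[C@]2(C)CC(O[Si](C(C)C)(C(C)C)C(C)C)=C[C@H](C)[C@@H]2[C@@H]1O
F7 | step 2 | (S)-O-acetylmandelate of 5 | COC1=CC(=O)[C@@]2(C)CC(O[Si](C(C)C)(C(C)C)C(C)C)=C[C@@H](C)[C@H]2[C@H]1OC(=O)[C@@H](OC(C)=O)c3ccccc3
F8 | step 2 | (S)-O-acetylmandelate of F6 | COC1=CC(=O)[C@]2(C)CC(O[Si](C(C)C)(C(C)C)C(C)C)=C[C@H](C)[C@@H]2[C@@H]1OC(=O)[C@@H](OC(C)=O)c3ccccc3
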